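## Structural features

The target is a 3,4-dibenzyl-γ-butyrolactone lignan. It has one five-membered lactone (O1, C2 carbonyl, C3, C4, C5) that carries a 3,4,5-trimethoxybenzyl group on C3 through Cb (ring B) and a 4-hydroxy-3,5-dimethoxybenzyl group on C4 through Ca (ring A). The arenes are not fused to the lactone and differ only in the para substituent. C3 and C4 are adjacent stereocentres, both R, with the two benzyl groups trans. C3 is α to the carbonyl, so it can be epimerised, and trans is the thermodynamic arrangement. C4 has no acidifying neighbour, bears only carbon and hydrogen, and cannot be corrected once set. Fragile sites are the free, doubly ortho-methoxylated phenol of ring A, the lactone, and, in the intermediates, an α-methylene lactone whose double bond can migrate into the ring and erase C4. The real difficulty is the absolute configuration at C4, together with keeping two nearly identical arenes apart. The key step exploits that C5 is an unsubstituted OCH2 (a formaldehyde carbon) next to C4 and that C2–C3(–Cb)–C4 is a 2-(methoxycarbonyl)allyl unit. Addition of that unit through its γ carbon (C4) to formaldehyde, followed by lactonisation, gives the ring, C4 and an exocyclic methylene at Cb that accepts ring B.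

## Logic of the disconnections

**16 from 15.** The O–CH2Ph bond on the para oxygen of ring A is cut. A free phenol of this kind would not survive ozone, electrophilic bromine or the organometallic steps, so it is masked in the first step and released in the last. The gain is tactical only. The forward step must leave the lactone and both stereocentres alone, which neutral hydrogenolysis should do because 15 holds no other reducible group.

**15 from 14.** No skeletal bond is cut; only the configuration at C3 (the C3–H bond) is released, 14 being the same lactone with C3 unassigned. C3 is α to the carbonyl and trans is the thermodynamic arrangement, so C3 need not be controlled when ring B is attached. This reduces the stereochemical problem to C4. The forward step needs a base that enolises the lactone reversibly without opening it.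

**14 from 12 and 13.** The Cb–aryl bond to ring B is cut. This exposes Cb as the exocyclic methylene of an α-methylene lactone and ring B as a stock arylboron reagent. Nine carbons are removed in one convergent operation and the two arenes are distinguished by construction. The forward step must be a 1,4-addition with protonation that is faster than migration of the exocyclic double bond into the ring, since that migration would destroy C4.

**12 from 8 and 9.** Two bonds are cut, C4–C5 and O1–C2. C5 is an unsubstituted OCH2 and is therefore 9. What remains, C2–C3(=Cb)–C4 with Ca and ring A on C4, is a 2-(methoxycarbonyl)allyl fragment with its metal on the future Cb, that is 10, which comes from 8. This cut simplifies most: the ring, two skeletal bonds and the one stereocentre that cannot be repaired later come from an acyclic, achiral ester. The demands are attack through the γ carbon, a single geometry of 10, closure of 11 to the lactone, and a chiral ligand on chromium that selects one face of the γ carbon although 9 has no prochiral face.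

**8 from 6.** The primary C–Br bond is cut with allylic transposition, so the bromide traces back to a secondary allylic alcohol with a terminal methylene. The trisubstituted alkene thereby becomes the product of a standard aldehyde–acrylate coupling. The forward step must deliver bromide at the terminal carbon with the thermodynamic Z geometry and must be non-acidic, because a strong mineral acid would threaten the aryl benzyl ether.

**6 from 4 and 5.** The bond between the carbinol carbon and the α carbon of the acrylate is cut. Both pieces are simple, and no stereochemistry needs control because the carbinol centre disappears in the next step. The demand is on rate: 4 is an enolisable arylacetaldehyde and the coupling must outrun its self-condensation.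

**4 from 2.** The aldehyde carbon is traced back to the internal carbon of an allyl group, the terminal CH2 being excised by way of 3. The allylarene is stable and storable whereas 4 is not, so the sensitive aldehyde is made only when needed. The oxidant must take the monosubstituted alkene and leave the electron-rich arene and the benzyl ether.

**2 from 1.** The same O–benzyl bond is cut, back to the commercial allylphenol. The hindered but acidic phenol should alkylate cleanly on oxygen.

## Other disconnections considered

**Alternative 1:** The two bonds from the ring to the benzylic carbons, C4–Ca and C3–Cb, are cut, and the lactone ring is kept as a butenolide with a chiral acetal at C5.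
- Forward key step: the lithiated dithiane A1 (masked acyl anion of ring A) adds 1,4 to the menthyloxybutenolide A2 on the face away from the C5 alkoxy group. The lactone enolate is then trapped by 3,4,5-trimethoxybenzyl bromide A3 on the face away from the new C4 substituent, which should give the 3,4-trans-4,5-trans adduct A4.
- In its favour: two skeletal bonds and both ring stereocentres arise in one flask under substrate control by a crystalline auxiliary. The trans relation is kinetic, so no epimerisation step is needed, and three pieces are joined convergently.
- Against it here: C5 arrives at the acetal level and Ca at the dithioketal level. A4 therefore needs a reductive desulfurisation and a hydride reduction of C5 with relactonisation before the benzyl ether is removed. The auxiliary and the sulfur are stoichiometric, and A2 needs its own preparation and separation of C5 epimers.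
- Comparison: on stereochemical security this plan is the better one, because its control elements are established on this substrate class while the chosen plan rests on an untested induction. On skeletal bonds per key step the two are equal, and on convergence this plan is equal or better. The chosen plan is better in redox economy (every skeletal carbon enters at its final oxidation level), needs no stoichiometric auxiliary and uses a catalytic source of chirality. Overall step counts are similar, about eight operations either way.

**Alternative 2:** The aryl–Ca bond of ring A and the C3–Cb bond are cut; the lactone ring and C4 come from the chiral pool as the cyclopropane-fused lactone A5.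
- Forward key step: the arylmagnesium bromide A6 with catalytic CuI opens the activated cyclopropane of A5 at its CH2 carbon (homoconjugate addition, the malonate-type enolate being the leaving group). This forms the aryl–Ca bond without touching the stereocentre. The enolate is benzylated in the same pot with A3 to give A7; demethoxycarbonylation, equilibration of C3 and hydrogenolysis would follow.
- In its favour: the configuration at C4 is bought and not made, so its enantiopurity should equal that of A5. Two skeletal bonds form in one pot, A5 is one step from cheap materials, and the sequence is shorter (about six steps against eight).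
- Against it here: A6 must be made from a protected aryl bromide that needs its own preparation. A magnesium malonate enolate is a sluggish nucleophile for building a quaternary centre, so the one-pot trapping may have to become a separate deprotonation–alkylation. An ester carbon is carried in only to be removed under hot halide conditions, and C3 then needs the same thermodynamic correction as in the chosen plan.
- Comparison: both plans treat C4 as the crux. This one is better on security of C4 and on step count, equal on the handling of C3, and worse in atom economy (sacrificial ester, stoichiometric organomagnesium) and in the harshness of its late steps. The chosen plan offers a catalytic enantioselective entry that does not depend on a chiral-pool building block, at the price of an unproven selectivity.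

**Alternative 3:** Only the C2–C3 bond is cut, which opens the lactone to the selenocarbonate A8 of a homoallylic alcohol whose alkene is the styrene of ring B.
- Forward key step: a trialkyltin hydride with an azo initiator removes the arylseleno group. The alkoxycarbonyl radical adds 5-exo-trig to the proximal alkene carbon (C3), the benzylic radical at Cb is reduced, and the ring closes to A9, which is identical with 15.
- In its favour: it would give 15 directly under neutral conditions. The addition should be fast because it produces a benzylic radical, and the C3–C4 trans relation should be favoured kinetically with the C4 substituent pseudo-equatorial, so no enolate chemistry is needed.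
- Against it here: the step makes one skeletal bond and sets only C3, the centre that can be corrected anyway. C4 must be built beforehand in a separate enantioselective synthesis of the branched alcohol. A8 requires a chloroformate-level activation and a selenol, and tin residues must be removed from a late intermediate.
- Comparison: mechanistically this is the equal or the better for C3, and it lands on the same compound as step 7 of the chosen plan. Structurally it is weaker, because it leaves the C4 problem to the precursor. In step economy it is worse: the route to A8 (asymmetric alkylation, alkene construction, acylation) should take more steps than the five that lead to 12.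

Key step: step 5

Assumption: the antipode of the chromium ligand that gives R at C4 cannot be predicted from the higher-aldehyde cases; it is taken to be identified in the first runs, and the route is written for that antipode.

Remark on the structures: re-derivation of the descriptors gives 16 as (3R,4R) with the benzyl groups trans, 12 as R with the same spatial arrangement at C4, and 8 as Z (CH2Br and CH2Ar cis, ester trans to CH2Ar); no structure needed correction. The design is tightened in three places: a non-acidic bromination (step 4), catalytic chromium with a tridentate ligand, and Cp2ZrCl2 in place of a chlorosilane, which would react with 9 (step 5).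

## Route

Step 1
Reactants: 1 4-allyl-2,6-dimethoxyphenol
Product: 2 5-allyl-2-(benzyloxy)-1,3-dimethoxybenzene
Conditions: BnBr (1.1 equiv), K2CO3 (1.5 equiv), DMF, rt to 50 °C
Reagents that add atoms: benzyl bromide, BrCc1ccccc1
Why: Williamson ether synthesis on the phenoxide of 1; the benzyl ether should tolerate ozone at −78 °C, amine bases, the sulfonium bromination, low-valent chromium and rhodium, and is removed at the end by neutral hydrogenolysis.

Step 2
Reactants: 2 5-allyl-2-(benzyloxy)-1,3-dimethoxybenzene
Product: 4 2-(4-benzyloxy-3,5-dimethoxyphenyl)acetaldehyde, via ozonide 3 (not isolated)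
Conditions: O3, CH2Cl2, −78 °C (Sudan red 7B as end-point indicator); PPh3 (1.1 equiv), −78 °C to rt; short silica pad, used the same day
Reagents that add atoms: ozone, [O-][O+]=O
Why: Ozonolysis with reductive work-up (Criegee mechanism): the monosubstituted alkene should react with ozone much faster than the alkoxyarenes, the indicator marks the end point before the rings are attacked, and PPh3 reduces ozonide 3 to the aldehyde. 4 is enolisable and air-sensitive and is therefore not stored.

Step 3
Reactants: 4 2-(4-benzyloxy-3,5-dimethoxyphenyl)acetaldehyde, 5 methyl acrylate
Product: 6 methyl 4-(4-benzyloxy-3,5-dimethoxyphenyl)-3-hydroxy-2-methylidenebutanoate (racemic)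
Conditions: DABCO (1 equiv), 5 (3 equiv), 1,4-dioxane/H2O 1:1, rt
Reagents that add atoms: none
Why: Morita–Baylis–Hillman reaction: DABCO adds to 5, the ammonium enolate adds to the aldehyde carbon of 4, and proton transfer with loss of the amine gives the allylic alcohol; aqueous dioxane and a full equivalent of amine are chosen to speed the coupling past the self-aldol reaction of 4. The carbinol centre forms racemic and is erased in step 4.

Step 4
Reactants: 6 methyl 4-(4-benzyloxy-3,5-dimethoxyphenyl)-3-hydroxy-2-methylidenebutanoate
Product: 8 methyl (Z)-2-(bromomethyl)-4-(4-benzyloxy-3,5-dimethoxyphenyl)but-2-enoate, via alkoxysulfonium bromide 7 (not isolated)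
Conditions: NBS (1.3 equiv), Me2S (1.5 equiv), CH2Cl2, 0 °C, premixed; then 6, 0 °C to rt
Reagents that add atoms: N-bromosuccinimide, O=C1CCC(=O)N1Br
Why: Corey–Kim-type activation: the sulfonium salt from NBS and Me2S turns the hydroxyl into alkoxysulfonium 7, and bromide attacks the terminal methylene in an SN2' displacement with loss of dimethyl sulfoxide. The trisubstituted Z bromide (CH2Ar trans to the ester) is the thermodynamic isomer, and the non-acidic medium without free bromine should spare the aryl benzyl ether and the electron-rich ring, which hot HBr would endanger.

Step 5
Reactants: 8 methyl (Z)-2-(bromomethyl)-4-(4-benzyloxy-3,5-dimethoxyphenyl)but-2-enoate, 9 formaldehyde (monomer, ca. 1 M in THF, freshly cracked from paraformaldehyde)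
Product: 12 (R)-4-(4-benzyloxy-3,5-dimethoxybenzyl)-3-methylenedihydrofuran-2(3H)-one, via allylchromium species 10 (not isolated), via open-chain hydroxy ester 11 (not isolated)
Conditions: CrCl2 (10 mol%), L* (12 mol%; 1,8-bis[(4S)-4-isopropyl-4,5-dihydrooxazol-2-yl]-3,6-diphenyl-9H-carbazole or its antipode), iPr2NEt (30 mol%), Mn powder (2 equiv), Cp2ZrCl2 (1.2 equiv), THF, 0 °C to rt, slow addition of 8 and of 9 (3 equiv); aq. citric acid; then TsOH·H2O (cat.), CH2Cl2, rt
Reagents that add atoms: none
Why: Proposed new method: divalent chromium, regenerated by Mn, reduces the allylic C–Br bond of 8 in two one-electron steps to the ligand-bound allylchromium 10 (trivalent chromium), which adds to 9 through its γ carbon in a closed six-membered chair, forming C4–C5 and moving the double bond to the exocyclic Cb position, while Cp2ZrCl2 takes over the alkoxide and frees chromium for turnover. The alkoxide of 11 then closes the lactone by 5-exo-trig acyl substitution at the ester (O1–C2), completed by the acid treatment. The closest known reactions are the racemic zinc- or indium-mediated 2-(alkoxycarbonyl)allylation of formaldehyde and the chromium-catalysed enantioselective 2-(alkoxycarbonyl)allylation–lactonisation of higher aldehydes; their combination, an enantioselective addition to formaldehyde, is not established. C4 is the only new stereocentre and is controlled by the chiral tridentate ligand on chromium: since 9 has no prochiral face, the ligand must choose between the two diastereomeric chairs that present opposite faces of the γ carbon, the same choice that fixes the γ-carbon configuration when γ-substituted reagents add to higher aldehydes. The ester on the central allyl carbon is expected to hold 10 in one geometry (CH2Ar trans to CO2Me, hence pseudo-axial in the chair and pointing into the ligand sphere), which a clean facial preference requires because the two geometries would give opposite configurations from the same chair. γ-Regioselectivity is secured by the cyclic transition state, and slow addition of 8 with a slight excess of ligand over CrCl2 should keep reductive coupling of the bromide and ligand-free background addition low. Which antipode of L* gives R is to be found in the first experiments, and the enantiomeric purity of 12 is to be checked by chiral HPLC before going on.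

Step 6
Reactants: 12 (R)-4-(4-benzyloxy-3,5-dimethoxybenzyl)-3-methylenedihydrofuran-2(3H)-one, 13 3,4,5-trimethoxyphenylboronic acid
Product: 14 (4R)-4-(4-benzyloxy-3,5-dimethoxybenzyl)-3-(3,4,5-trimethoxybenzyl)dihydrofuran-2(3H)-one (mixture of C3 epimers)
Conditions: 13 (2 equiv), [Rh(cod)OH]2 (2.5 mol%), 1,4-dioxane/H2O 10:1, 50 °C
Reagents that add atoms: none
Why: Rhodium-catalysed 1,4-addition of an arylboronic acid (Hayashi–Miyaura type) to an α-methylene carbonyl compound: aryl transfer from boron to monovalent rhodium, insertion of the exocyclic alkene with the aryl group going to Cb, and protonolysis of the oxa-π-allylrhodium by water. C3 is set by this protonation, expected mainly on the face away from the C4 substituent (cis), so no selectivity is demanded here and step 7 corrects it; the hydroxo complex needs no added base, which should keep the exocyclic alkene from migrating into the ring before it reacts.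

Step 7
Reactants: 14 (4R)-4-(4-benzyloxy-3,5-dimethoxybenzyl)-3-(3,4,5-trimethoxybenzyl)dihydrofuran-2(3H)-one (mixture of C3 epimers)
Product: 15 (3R,4R)-4-(4-benzyloxy-3,5-dimethoxybenzyl)-3-(3,4,5-trimethoxybenzyl)dihydrofuran-2(3H)-one
Conditions: DBU (1 equiv), toluene, 80 °C
Reagents that add atoms: none
Why: Base-mediated epimerisation through the lactone enolate: only C3 is acidic, and equilibration should favour the isomer with the two benzyl groups on opposite faces of the ring (3R,4R); C4 has no acidic hydrogen and is not touched.

Step 8
Reactants: 15 (3R,4R)-4-(4-benzyloxy-3,5-dimethoxybenzyl)-3-(3,4,5-trimethoxybenzyl)dihydrofuran-2(3H)-one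
Product: 16 (3R,4R)-4-(4-hydroxy-3,5-dimethoxybenzyl)-3-(3,4,5-trimethoxybenzyl)dihydrofuran-2(3H)-one
Conditions: H2 (1 atm), 10% Pd/C, EtOAc/EtOH, rt
Reagents that add atoms: none
Why: Catalytic hydrogenolysis of the aryl benzyl ether; 15 holds no alkene, halide or other benzylic C–O bond (C5–O1 is not benzylic), so the lactone and both stereocentres should be unaffected.

## Compound list

1 | 4-allyl-2,6-dimethoxyphenol | C=CCc1cc(OC)c(O)c(OC)c1 | starting material
2 | 5-allyl-2-(benzyloxy)-1,3-dimethoxybenzene | C=CCc1cc(OC)c(OCc2ccccc2)c(OC)c1 | intermediate
3 | 3-[(4-benzyloxy-3,5-dimethoxyphenyl)methyl]-1,2,4-trioxolane (ozonide, racemic, not isolated) | COc1cc(CC2OCOO2)cc(OC)c1OCc1ccccc1 | intermediate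
4 | 2-(4-benzyloxy-3,5-dimethoxyphenyl)acetaldehyde | O=CCc1cc(OC)c(OCc2ccccc2)c(OC)c1 | intermediate
5 | methyl acrylate | C=CC(=O)OC | starting material
6 | methyl 4-(4-benzyloxy-3,5-dimethoxyphenyl)-3-hydroxy-2-methylidenebutanoate (racemic) | COC(=O)C(=C)C(O)Cc1cc(OC)c(OCc2ccccc2)c(OC)c1 | intermediate
7 | {[1-(4-benzyloxy-3,5-dimethoxyphenyl)-3-(methoxycarbonyl)but-3-en-2-yl]oxy}dimethylsulfonium bromide (racemic, not isolated) | COC(=O)C(=C)C(O[S+](C)C)Cc1cc(OC)c(OCc2ccccc2)c(OC)c1.[Br-] | intermediate
8 | methyl (Z)-2-(bromomethyl)-4-(4-benzyloxy-3,5-dimethoxyphenyl)but-2-enoate | COC(=O)/C(CBr)=C/Cc1cc(OC)c(OCc2ccccc2)c(OC)c1 | intermediate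
9 | formaldehyde | C=O | starting material
10 | [(Z)-4-(4-benzyloxy-3,5-dimethoxyphenyl)-2-(methoxycarbonyl)but-2-enyl]chromium species (trivalent chromium, bound to L*; SMILES written as the ligand-free dichloride; not isolated) | COC(=O)/C(C[Cr](Cl)Cl)=C/Cc1cc(OC)c(OCc2ccccc2)c(OC)c1 | intermediate
11 | methyl (3R)-4-(4-benzyloxy-3,5-dimethoxyphenyl)-3-(hydroxymethyl)-2-methylidenebutanoate (present as its metal alkoxide; SMILES of the free alcohol; not isolated) | COC(=O)C(=C)[C@H](CO)Cc1cc(OC)c(OCc2ccccc2)c(OC)c1 | intermediate
12 | (R)-4-(4-benzyloxy-3,5-dimethoxybenzyl)-3-methylenedihydrofuran-2(3H)-one | COc1cc(C[C@H]2COC(=O)C2=C)cc(OC)c1OCc1ccccc1 | intermediate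
13 | 3,4,5-trimethoxyphenylboronic acid | COc1cc(B(O)O)cc(OC)c1OC | starting material
14 | (4R)-4-(4-benzyloxy-3,5-dimethoxybenzyl)-3-(3,4,5-trimethoxybenzyl)dihydrofuran-2(3H)-one, mixture of C3 epimers | COc1cc(C[C@H]2COC(=O)C2Cc2cc(OC)c(OC)c(OC)c2)cc(OC)c1OCc1ccccc1 | intermediate
15 | (3R,4R)-4-(4-benzyloxy-3,5-dimethoxybenzyl)-3-(3,4,5-trimethoxybenzyl)dihydrofuran-2(3H)-one | COc1cc(C[C@H]2COC(=O)[C@@H]2Cc2cc(OC)c(OC)c(OC)c2)cc(OC)c1OCc1ccccc1 | intermediate
16 | (3R,4R)-4-(4-hydroxy-3,5-dimethoxybenzyl)-3-(3,4,5-trimethoxybenzyl)dihydrofuran-2(3H)-one | COc1cc(C[C@H]2COC(=O)[C@@H]2Cc2cc(OC)c(OC)c(OC)c2)cc(OC)c1O | target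

## Step count and least certain steps

Total step count: 8. Longest linear sequence: 8 steps (1 to 16); 5, 9 and 13 are bought and enter in steps 3, 5 and 6.

**Step 5 (key step, proposed new method).**
- Most likely failure: poor facial selectivity at the γ carbon. The formaldehyde end of the chair carries no substituent for the ligand to read, so the two diastereomeric chairs may differ too little in energy. Oligomerisation of 9 and reductive coupling of 8 may also lower the conversion.
- Fallback (known chemistry, sets out from 2 and returns at 15, bypassing steps 2 to 7):
  - 2 is hydroborated and oxidised (9-BBN, THF; NaOH, H2O2) to 3-(4-benzyloxy-3,5-dimethoxyphenyl)propan-1-ol F1.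
  - F1 is oxidised (TEMPO, PhI(OAc)2, MeCN/H2O) to 3-(4-benzyloxy-3,5-dimethoxyphenyl)propanoic acid F2.
  - Pivaloyl chloride and Et3N convert F2 into the mixed anhydride 3-(4-benzyloxy-3,5-dimethoxyphenyl)propanoic pivalic anhydride F3.
  - F3 acylates (S)-4-benzyloxazolidin-2-one (LiCl, THF) to (4S)-4-benzyl-3-[3-(4-benzyloxy-3,5-dimethoxyphenyl)propanoyl]oxazolidin-2-one F4.
  - Evans alkylation (NaN(SiMe3)2, THF, −78 °C; tert-butyl bromoacetate) on the face of the Z enolate away from the auxiliary benzyl group should give tert-butyl (3R)-3-{[(4S)-4-benzyl-2-oxooxazolidin-3-yl]carbonyl}-4-(4-benzyloxy-3,5-dimethoxyphenyl)butanoate F5.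
  - LiBH4 (THF, one equivalent of water, 0 °C) removes the auxiliary reductively and leaves the tert-butyl ester, giving tert-butyl (3R)-4-(4-benzyloxy-3,5-dimethoxyphenyl)-3-(hydroxymethyl)butanoate F6.
  - CF3CO2H in CH2Cl2 closes F6 to (R)-4-(4-benzyloxy-3,5-dimethoxybenzyl)dihydrofuran-2(3H)-one F7.
  - Deprotonation (LiN(SiMe3)2, THF, −78 °C) and alkylation with 3,4,5-trimethoxybenzyl bromide on the face away from the C4 substituent should give 15 directly.

**Step 3.**
- Most likely failure: enolisation and self-aldol condensation of the arylacetaldehyde during the slow amine-catalysed coupling, because 4 is both acidic at Ca and unhindered.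
- Fallback (sets out from 4 and returns at 6): methyl propiolate is hydroaluminated at its α carbon (iBu2AlH, N-methylmorpholine N-oxide, THF, 0 °C) to methyl 2-(diisobutylalumanyl)prop-2-enoate F8. This preformed α-metallated acrylate should add to 4 within hours at 0 °C, and aqueous work-up gives 6 without long exposure of the aldehyde to an amine base.

**Step 6.**
- Most likely failure: migration of the exocyclic double bond of 12 into the ring, which would erase C4, promoted by rhodium hydride or by base at 50 °C. Heck-type β-hydride elimination or protodeboronation of 13 could also consume the reagents.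
- Fallback (sets out from 12 and returns at 14): 5-bromo-1,2,3-trimethoxybenzene is converted with Mg in THF into 3,4,5-trimethoxyphenylmagnesium bromide F9, which is added to 12 with catalytic CuI in THF at −40 °C. The 1,4-addition and protonation of the enolate with aqueous NH4Cl should give 14 under conditions too cold for double-bond migration.

**Step 2.**
- Most likely failure: over-oxidation of the electron-rich ring by ozone if the end point is missed, or degradation of the aldehyde (enolisation, autoxidation, aldol) during removal of the phosphine oxide.
- Fallback (sets out from 2 and returns at 4): 2 is dihydroxylated (OsO4 cat., N-methylmorpholine N-oxide, acetone/H2O) to 3-(4-benzyloxy-3,5-dimethoxyphenyl)propane-1,2-diol F10, a stable compound that can be purified and stored. Cleavage with NaIO4 on silica gel in CH2Cl2 at rt should then release 4, free of peroxides, immediately before step 3.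

## Further compounds

F1 | step 5 | 3-(4-benzyloxy-3,5-dimethoxyphenyl)propan-1-ol | COc1cc(CCCO)cc(OC)c1OCc1ccccc1
F2 | step 5 | 3-(4-benzyloxy-3,5-dimethoxyphenyl)propanoic acid | COc1cc(CCC(=O)O)cc(OC)c1OCc1ccccc1
F3 | step 5 | 3-(4-benzyloxy-3,5-dimethoxyphenyl)propanoic pivalic anhydride | COc1cc(CCC(=O)OC(=O)C(C)(C)C)cc(OC)c1OCc1ccccc1
F4 | step 5 | (4S)-4-benzyl-3-[3-(4-benzyloxy-3,5-dimethoxyphenyl)propanoyl]oxazolidin-2-one | COc1cc(CCC(=O)N2[C@@H](Cc3ccccc3)COC2=O)cc(OC)c1OCc1ccccc1
F5 | step 5 | tert-butyl (3R)-3-{[(4S)-4-benzyl-2-oxooxazolidin-3-yl]carbonyl}-4-(4-benzyloxy-3,5-dimethoxyphenyl)butanoate | COc1cc(C[C@H](CC(=O)OC(C)(C)C)C(=O)N2[C@@H](Cc3ccccc3)COC2=O)cc(OC)c1OCc1ccccc1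
F6 | step 5 | tert-butyl (3R)-4-(4-benzyloxy-3,5-dimethoxyphenyl)-3-(hydroxymethyl)butanoate | COc1cc(C[C@H](CC(=O)OC(C)(C)C)CO)cc(OC)c1OCc1ccccc1
F7 | step 5 | (R)-4-(4-benzyloxy-3,5-dimethoxybenzyl)dihydrofuran-2(3H)-one | COc1cc(C[C@H]2COC(=O)C2)cc(OC)c1OCc1ccccc1
F8 | step 3 | methyl 2-(diisobutylalumanyl)prop-2-enoate | COC(=O)C(=C)[Al](CC(C)C)CC(C)C
F9 | step 6 | 3,4,5-trimethoxyphenylmagnesium bromide | COc1cc([Mg]Br)cc(OC)c1OC
F10 | step 2 | 3-(4-benzyloxy-3,5-dimethoxyphenyl)propane-1,2-diol (racemic) | COc1cc(CC(O)CO)cc(OC)c1OCc1ccccc1
A1 | alternative 1 | 2-(4-benzyloxy-3,5-dimethoxyphenyl)-1,3-dithiane | COc1cc(C2SCCCS2)cc(OC)c1OCc1ccccc1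
A2 | alternative 1 | (5R)-5-[(1R,2S,5R)-menthyloxy]furan-2(5H)-one | O=C1C=C[C@H](O[C@@H]2C[C@H](C)CC[C@H]2C(C)C)O1
A3 | alternative 1 | 3,4,5-trimethoxybenzyl bromide | COc1cc(CBr)cc(OC)c1OC
A4 | alternative 1 | (3R,4R,5R)-4-[2-(4-benzyloxy-3,5-dimethoxyphenyl)-1,3-dithian-2-yl]-5-[(1R,2S,5R)-menthyloxy]-3-(3,4,5-trimethoxybenzyl)dihydrofuran-2(3H)-one (3,4-trans-4,5-trans) | COc1cc(C2([C@H]3[C@H](O[C@@H]4C[C@H](C)CC[C@H]4C(C)C)OC(=O)[C@@H]3Cc3cc(OC)c(OC)c(OC)c3)SCCCS2)cc(OC)c1OCc1ccccc1
A5 | alternative 2 | methyl (1S,5R)-2-oxo-3-oxabicyclo[3.1.0]hexane-1-carboxylate | COC(=O)[C@]12C[C@H]1COC2=O
A6 | alternative 2 | (4-benzyloxy-3,5-dimethoxyphenyl)magnesium bromide | COc1cc([Mg]Br)cc(OC)c1OCc1ccccc1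
A7 | alternative 2 | methyl (3R,4R)-4-(4-benzyloxy-3,5-dimethoxybenzyl)-2-oxo-3-(3,4,5-trimethoxybenzyl)tetrahydrofuran-3-carboxylate (benzyl groups trans) | COc1cc(C[C@H]2COC(=O)[C@@]2(Cc2cc(OC)c(OC)c(OC)c2)C(=O)OC)cc(OC)c1OCc1ccccc1
A8 | alternative 3 | O-[(2R,3E)-2-(4-benzyloxy-3,5-dimethoxybenzyl)-4-(3,4,5-trimethoxyphenyl)but-3-en-1-yl] Se-phenyl carbonoselenoate | COc1cc(C[C@H](/C=C/c2cc(OC)c(OC)c(OC)c2)COC(=O)[Se]c2ccccc2)cc(OC)c1OCc1ccccc1
A9 | alternative 3 | (3R,4R)-4-(4-benzyloxy-3,5-dimethoxybenzyl)-3-(3,4,5-trimethoxybenzyl)dihydrofuran-2(3H)-one (identical with 15) | COc1cc(C[C@H]2COC(=O)[C@@H]2Cc2cc(OC)c(OC)c(OC)c2)cc(OC)c1OCc1ccccc1
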